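## Analysis of the target

Cryptomerin B (15) is a biflavone of the hinokiflavone type in which two 2-aryl-4H-chromen-4-ones are joined by a diaryl ether from C6 of unit 1 to C4''' of the 2-aryl ring of unit 2 (unit 1: chromone atoms unprimed, aryl ring primed; unit 2: chromone atoms double-primed, aryl ring triple-primed). The molecule is achiral and has no stereocentre, so the whole difficulty lies in placing and differentiating eight oxygen substituents on four aromatic rings. Ring A of unit 1 carries three contiguous, differently capped oxygens (C5–OH, C6–OAr, C7–OMe) and its ring B a C4'–OMe, whereas ring A of unit 2 has the phloroglucinol pattern with free C5''–OH and C7''–OH and the ring oxygen on C8a''. The sensitive features are three free phenols (two hydrogen-bonded to a C4 carbonyl), two methyl ethers that must survive to the end, and two pyranones that accept nucleophiles at C2 and open under hot hydroxide. Three things make the synthesis hard: telling the C5 oxygen of unit 1 from the C7 and C4' methyl ethers, building ring A of unit 2 without having to differentiate three phenolic hydroxyls, and forming a diaryl ether at an oxygen flanked by two alkoxy groups. The plan is built on ring A of unit 2, where the oxygen-bearing carbons C5'', C7'' and C8a'' stand ortho, para and ortho to the carbon that carries the C4'' carbonyl. Each of these three C–O bonds can therefore be made by nucleophilic aromatic substitution on a symmetric 2,4,6-trifluorophenyl ketone, the O1''–C8a'' bond intramolecularly as the ring-closing event.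

## Retrosynthetic reasoning

**15 to 14.** The free hydroxyls at C5, C5'' and C7'' are traced back to one methyl and two benzyl ethers. Benzyl is chosen on unit 2 because those oxygens have to arrive as neutral ethers, and methyl is accepted at C5 because it comes with the symmetric ring A precursor of unit 1. Of the three methyl ethers in 14 only the one at C5 sits peri to a carbonyl, so a Lewis acid that chelates to C4=O can remove it together with the benzyl groups and spare the C7 and C4' methyl ethers. The forward step has to achieve exactly that discrimination in one operation.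

**14 to 12 (through 13).** The C5''–O and C7''–O bonds are cut back to C–F bonds. Both carbons are activated by the C4'' carbonyl, so fluorine serves as a masked hydroxyl that survives everything before it. The incoming oxygen has to be capped with benzyl: a free phenoxide formed in the first exchange would switch the ring off for the second, whereas the neutral ether 13 does not.

**12 to 11 (key disconnection).** The O1''–C8a'' bond is cut, which opens the pyranone of unit 2 to the 1,3-diketone 11 with an intact 2,4,6-trifluorophenyl ring. The cut is made here because the ring oxygen is the third oxygen of this ring that sits ortho or para to the carbonyl-bearing carbon, so it too can arrive by displacement of fluoride. The gain is that the fluorinated ring of 11 is symmetric: no hydroxyl ever needs protecting or differentiating, and either ortho fluoride leads to the same product. The forward reaction must deliver the enolate oxygen to an ortho carbon and leave the para fluoride untouched.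

**11 to 8 and 9 (through 10).** The bond between the methylene carbon (future C3'') and the aroyl carbon (future C2'') is cut, a Claisen disconnection. Ester 8 contributes C2'' together with the whole of unit 1 and the phenylene bridge, and ketone 9, as its enolate 10, contributes C3'', C4'' and the fluorinated ring. This is the convergent point of the route: a fully built unit 1 meets a purchased ketone, and the ester it needs has been in the molecule since the first step.

**8 to 7.** The C4–C4a bond of unit 1 is cut, an intramolecular Friedel–Crafts acylation in the forward sense. The aryl ring of 7 is symmetric about its O–C axis and both positions ortho to the vinyl ether oxygen are activated by two methoxy groups, so no regiochemical question arises. Once the ring is closed, the two methoxy groups become the distinguishable C5 and C7 substituents.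

**7 to 5 and 6.** The O1–C2 bond is cut, a conjugate addition of phenol 5 to ynoate 6. The alkyne supplies C2, C3 and C4 in the correct oxidation state and brings ring B with its methoxy group in place, so no chalcone oxidation or dehydrogenation is needed.

**5 to 3 (through 4).** The phenolic C–O bond is traced back to the C–CHO bond of 3, an oxidative aryl migration in the forward direction that passes through formate 4. The formyl group of 1 is a stand-in for the future O1 of unit 1, and it keeps that position distinct from the oxygen that forms the diaryl ether.

**3 to 1 and 2.** The diaryl ether is cut at O–C4''', the phenoxide of 1 displacing fluoride from 2. The ester of 2 has two roles: it activates the fluoride here and later becomes the acyl donor of the Claisen step. Compound 1 brings the 1,2,3-trioxygenated pattern of ring A of unit 1 with its central oxygen already free.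

## Alternatives that were turned down

Alternative 1: the phenylene ring grown on oxygen by a pyranone cycloaddition. The bridging ring of the diaryl ether is not coupled but constructed, by disconnecting its C2'''–C3''' and C4'''–C5''' bonds. The forward step is a [4+2] cycloaddition between methyl coumalate A2 and the aryl ethynyl ether A3, followed by decarboxylative aromatisation of the bicyclic adduct to methyl 4-[4-(benzyloxy)-2,6-dimethoxyphenoxy]benzoate A1.
- For: the polarisation of the partners should give the para isomer, since the nucleophilic terminal carbon of A3 bonds to C6 of A2. The reaction is neutral and metal-free, and no hindered, weakly nucleophilic phenoxide has to attack a weakly activated aryl fluoride. On this single bond it is stronger than step 1 of the chosen route.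
- Against: A3 is a sensitive ynol ether that itself takes several steps to prepare. A1 still needs debenzylation before it reaches the stage of 5, which the chosen route reaches in two steps from 1 and 2.
- Comparison: the inventive step is spent on the diaryl ether, which is not the central problem. Both chromone rings and the whole oxygen pattern of unit 2 would still have to be solved by other means. The chosen strategy accepts a forcing but conventional ether formation, with a copper-catalysed fallback, and puts its key step where the differentiation problem is.

Alternative 2: both peri hydroxyls installed last by directed C–H oxidation. The C5–O and C5''–O bonds are disconnected to C–H bonds of the 5,5''-dideoxy biflavone ether A5. In the forward step the ruthenium catalyst A6 and the iodine oxidant A7, in a strongly acidic medium, hydroxylate both positions under direction by the C4 and C4'' carbonyls, and the product is 7''-O-pivaloylcryptomerin B A4. Catalyst A6 is the chloride-bridged dimer [RuCl2(p-cymene)]2 of divalent ruthenium, and oxidant A7 is the trivalent iodine reagent PhI(OCOCF3)2.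
- For: the two chelated hydroxyls appear directly as free OH groups. Neither a selective demethylation nor a phloroglucinol-type ring is needed, and A5 comes from simpler resorcinol-type building blocks. On step count and on the C5/C7 differentiation of unit 1 it is at least as strong as the chosen route.
- Against: A5 is a polyether with several electron-rich rings, and oxidant A7 in strong acid can oxidise such rings by electron transfer. The C5–H of unit 1 is buttressed by the C6 aryloxy group, which hinders cyclometalation by A6. The first-formed 5-hydroxy product has a free para position (C8) and is exposed to further oxidation towards a quinone. Two such events must succeed on the same molecule at the very end, and A4 still needs its pivalate removed.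
- Comparison: the chosen strategy never exposes the assembled skeleton to an oxidant. Every oxygen is placed by the position of a C–F bond or by the symmetry of a starting material, and the only late selectivity is a chelation-controlled ether cleavage.

Alternative 3: ring A of unit 1 from a squarate-derived cyclobutenone. The C4a–C5 bond is disconnected, and with it ring A of unit 1. Thermolysis of the racemic cyclobutenone A9, which carries a 4-pyranon-2-yl group on its sp3 carbon, should open the four-membered ring to a dienylketene. The ketene carbon then bonds to the neighbouring pyranone carbon in a 6π closure, and tautomerisation gives methyl 4-{[5-hydroxy-7-methoxy-2-(4-methoxyphenyl)-4-oxo-4H-chromen-6-yl]oxy}benzoate A8.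
- For: the C5 hydroxyl is born free from the ketene carbonyl, while the C6 aryloxy and C7 methoxy groups are fixed by the substitution of the four-membered ring. Unit 1 is regiodefined from the start with no demethylation at all, and on that point it is cleaner than the chosen route.
- Against: A9 needs an unsymmetrically substituted squaric acid derivative, reduction to the level of the 4-H cyclobutenone and a cross-coupling with a metallated 2-aryl-4-pyranone. That is several steps of specialised chemistry for a ring that the chosen route obtains from compound 1. The free C5 hydroxyl of A8 would consume base or need protection in the Claisen step, and unit 2 remains unsolved.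
- Comparison: the chosen route reaches the corresponding unit 1 ester 8 in four steps and pays for it with one chelation-directed demethylation merged into the final deprotection. Its key step addresses the more difficult ring A of unit 2.

Key step: step 6

Remark on the chemistry: 7 is drawn as the Z isomer expected from anti addition, and any E isomer should converge under the acid of step 4; in step 7 the para fluoride (C7'') is assumed to be exchanged first, and the opposite order would lead to the same product 14.

## Route

Step 1
Reactants: 1 syringaldehyde (4-hydroxy-3,5-dimethoxybenzaldehyde); 2 methyl 4-fluorobenzoate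
Product: 3 methyl 4-(4-formyl-2,6-dimethoxyphenoxy)benzoate
Conditions: K2CO3 (2 equiv), DMSO, 120 °C
Reagents that add atoms: none
Why: Nucleophilic aromatic substitution: the phenoxide of 1 adds para to the ester of 2, which stabilises the Meisenheimer anion, and fluoride leaves; aldehyde and methyl ester are inert to anhydrous K2CO3, and the aldehyde is kept as the masked phenol oxygen.

Step 2
Reactants: 3 methyl 4-(4-formyl-2,6-dimethoxyphenoxy)benzoate
Product: 5 methyl 4-(4-hydroxy-2,6-dimethoxyphenoxy)benzoate, via aryl formate 4 (not isolated)
Conditions: mCPBA, CH2Cl2, 0 °C → rt; then Et3N (cat.), MeOH, rt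
Reagents that add atoms: mCPBA, O=C(OO)c1cccc(Cl)c1
Why: Baeyer–Villiger (Dakin-type) oxidation: the aryl group, with a para aryloxy donor, should migrate in the Criegee intermediate in preference to hydride and give formate 4; amine-catalysed methanolysis frees the phenol, and ester exchange at the methyl benzoate in methanol is degenerate.

Step 3
Reactants: 5 methyl 4-(4-hydroxy-2,6-dimethoxyphenoxy)benzoate; 6 ethyl 3-(4-methoxyphenyl)prop-2-ynoate
Product: 7 ethyl (Z)-3-{3,5-dimethoxy-4-[4-(methoxycarbonyl)phenoxy]phenoxy}-3-(4-methoxyphenyl)prop-2-enoate
Conditions: Cs2CO3 (0.3 equiv), DMF, 80 °C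
Reagents that add atoms: none
Why: Base-catalysed oxa-Michael addition of a phenoxide to an ynoate (first half of the Ruhemann flavone synthesis); the hydroxyl of 5 is unhindered because both methoxy groups are meta to it, and anti addition places the aryloxy group cis to the ester, the geometry needed for ring closure.

Step 4
Reactants: 7 ethyl (Z)-3-{3,5-dimethoxy-4-[4-(methoxycarbonyl)phenoxy]phenoxy}-3-(4-methoxyphenyl)prop-2-enoate
Product: 8 methyl 4-{[5,7-dimethoxy-2-(4-methoxyphenyl)-4-oxo-4H-chromen-6-yl]oxy}benzoate
Conditions: P2O5/MeSO3H (Eaton's reagent), 60 °C
Reagents that add atoms: none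
Why: Intramolecular Friedel–Crafts acylation (second half of the Ruhemann synthesis): the push–pull ester ionises in the dehydrating acid to an acylium ion stabilised by the β-aryloxy and β-anisyl groups, which attacks the carbon ortho to the vinyl ether oxygen and ortho/para to the two methoxy groups; the two such carbons are equivalent by symmetry, and the simple benzoate ester cannot ionise comparably and should stay intact.

Step 5
Reactants: 8 methyl 4-{[5,7-dimethoxy-2-(4-methoxyphenyl)-4-oxo-4H-chromen-6-yl]oxy}benzoate; 9 2',4',6'-trifluoroacetophenone
Product: 11 1-(2,4,6-trifluorophenyl)-3-(4-{[5,7-dimethoxy-2-(4-methoxyphenyl)-4-oxo-4H-chromen-6-yl]oxy}phenyl)propane-1,3-dione, via lithium enolate 10 (not isolated)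
Conditions: LiN(SiMe3)2 (2.5 equiv), 9 (2.5 equiv), THF, −78 °C; then 8, −78 °C → rt; 1 M HCl
Reagents that add atoms: none
Why: Crossed Claisen condensation of a preformed ketone lithium enolate with a non-enolisable aromatic ester; a second equivalent of 10 deprotonates the product, whose chelated lithium enolate drives the equilibrium, and the silylamide base is too hindered to attack C–F or the ester. Any 12 formed by early ring closure merges with the material of step 6.

Step 6
Reactants: 11 1-(2,4,6-trifluorophenyl)-3-(4-{[5,7-dimethoxy-2-(4-methoxyphenyl)-4-oxo-4H-chromen-6-yl]oxy}phenyl)propane-1,3-dione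
Product: 12 6-[4-(5,7-difluoro-4-oxo-4H-chromen-2-yl)phenoxy]-5,7-dimethoxy-2-(4-methoxyphenyl)-4H-chromen-4-one
Conditions: K2CO3 (2 equiv), dry DMF (dilute), 50 °C
Reagents that add atoms: none
Why: K2CO3 turns the acidic diketone 11 into its potassium enolate, and the enolate oxygen that sits on the carbon carrying the aryloxyphenyl group adds to an ortho C–F carbon of the trifluorophenyl ring. The resulting Meisenheimer anion is delocalised into the adjacent ketone (the future C4'' carbonyl) and stabilised inductively by the remaining fluorines, and loss of fluoride restores aromaticity to give the 5,7-difluoroflavone 12. The nearest established reaction is the ring closure of 1-(2-fluoroaryl)-1,3-diketones to chromones and flavones under mild base, an intramolecular SNAr. The pyranone closes by O–C bond formation at a trigonal aromatic carbon in a six-membered addition–elimination, formally 6-endo-trig with respect to the C4a''–C8a'' bond that relays the charge to the carbonyl, and the cis-enol geometry holds the oxygen next to the ortho carbon. No stereocentre is formed. The step needs oxygen and not carbon to attack, and an ortho and not the para fluoride to leave: attack by C3'' or by the other carbonyl oxygen would require a four-membered ring, the para carbon cannot be reached from within the molecule, and the two ortho fluorides are equivalent by the symmetry of the ring. Carbonate is not a nucleophile that could compete for the aryl fluorides, and dry, dilute conditions hold back intermolecular displacement and retro-Claisen cleavage. Both surviving C–F bonds keep their ortho or para relationship to the C4'' carbonyl, which is what step 7 relies on.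

Step 7
Reactants: 12 6-[4-(5,7-difluoro-4-oxo-4H-chromen-2-yl)phenoxy]-5,7-dimethoxy-2-(4-methoxyphenyl)-4H-chromen-4-one
Product: 14 6-{4-[5,7-bis(benzyloxy)-4-oxo-4H-chromen-2-yl]phenoxy}-5,7-dimethoxy-2-(4-methoxyphenyl)-4H-chromen-4-one, via 7''-benzyloxy-5''-fluoro monoether 13 (not isolated)
Conditions: BnOH (3 equiv), NaH (2.6 equiv), DMF, 0 °C → 60 °C
Reagents that add atoms: benzyl alcohol, OCc1ccccc1
Why: Twofold intermolecular SNAr by NaOCH2Ph: the C5'' and C7'' fluorides are ortho and para to the C4'' carbonyl, and the neutral benzyl ether formed in the first exchange does not switch the ring off as a phenoxide would. The methoxy groups of unit 1 are far poorer leaving groups on a more electron-rich ring, and the bridging ether oxygen sits on carbons that are not comparably activated.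

Step 8
Reactants: 14 6-{4-[5,7-bis(benzyloxy)-4-oxo-4H-chromen-2-yl]phenoxy}-5,7-dimethoxy-2-(4-methoxyphenyl)-4H-chromen-4-one
Product: 15 cryptomerin B (6-[4-(5,7-dihydroxy-4-oxo-4H-chromen-2-yl)phenoxy]-5-hydroxy-7-methoxy-2-(4-methoxyphenyl)-4H-chromen-4-one)
Conditions: BCl3 (8 equiv), C6HMe5 (6 equiv), CH2Cl2, −78 °C → 0 °C; then MeOH, H2O
Reagents that add atoms: none
Why: Lewis-acid ether cleavage: BCl3 removes both benzyl ethers, the benzyl cations being trapped by C6HMe5, and cleaves the peri C5 methyl ether of unit 1 through a six-membered boron chelate with the C4 carbonyl; the non-chelated C7 and C4' methyl ethers and the diaryl ether should be left alone at or below 0 °C.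

## Compound list

1 | syringaldehyde (4-hydroxy-3,5-dimethoxybenzaldehyde) | COc1cc(C=O)cc(OC)c1O | starting material
2 | methyl 4-fluorobenzoate | COC(=O)c1ccc(F)cc1 | starting material
3 | methyl 4-(4-formyl-2,6-dimethoxyphenoxy)benzoate | COC(=O)c1ccc(Oc2c(OC)cc(C=O)cc2OC)cc1 | intermediate
4 | methyl 4-[4-(formyloxy)-2,6-dimethoxyphenoxy]benzoate | COC(=O)c1ccc(Oc2c(OC)cc(OC=O)cc2OC)cc1 | intermediate
5 | methyl 4-(4-hydroxy-2,6-dimethoxyphenoxy)benzoate | COC(=O)c1ccc(Oc2c(OC)cc(O)cc2OC)cc1 | intermediate
6 | ethyl 3-(4-methoxyphenyl)prop-2-ynoate | CCOC(=O)C#Cc1ccc(OC)cc1 | starting material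
7 | ethyl (Z)-3-{3,5-dimethoxy-4-[4-(methoxycarbonyl)phenoxy]phenoxy}-3-(4-methoxyphenyl)prop-2-enoate | CCOC(=O)/C=C(\Oc1cc(OC)c(Oc2ccc(C(=O)OC)cc2)c(OC)c1)c1ccc(OC)cc1 | intermediate
8 | methyl 4-{[5,7-dimethoxy-2-(4-methoxyphenyl)-4-oxo-4H-chromen-6-yl]oxy}benzoate | COC(=O)c1ccc(Oc2c(OC)cc3oc(-c4ccc(OC)cc4)cc(=O)c3c2OC)cc1 | intermediate
9 | 2',4',6'-trifluoroacetophenone, 1-(2,4,6-trifluorophenyl)ethanone | CC(=O)c1c(F)cc(F)cc1F | starting material
10 | lithium 1-(2,4,6-trifluorophenyl)ethenolate | [Li]OC(=C)c1c(F)cc(F)cc1F | intermediate
11 | 1-(2,4,6-trifluorophenyl)-3-(4-{[5,7-dimethoxy-2-(4-methoxyphenyl)-4-oxo-4H-chromen-6-yl]oxy}phenyl)propane-1,3-dione (drawn as the diketo form) | COc1ccc(-c2cc(=O)c3c(OC)c(Oc4ccc(C(=O)CC(=O)c5c(F)cc(F)cc5F)cc4)c(OC)cc3o2)cc1 | intermediate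
12 | 6-[4-(5,7-difluoro-4-oxo-4H-chromen-2-yl)phenoxy]-5,7-dimethoxy-2-(4-methoxyphenyl)-4H-chromen-4-one | COc1ccc(-c2cc(=O)c3c(OC)c(Oc4ccc(-c5cc(=O)c6c(F)cc(F)cc6o5)cc4)c(OC)cc3o2)cc1 | intermediate
13 | 6-{4-[7-(benzyloxy)-5-fluoro-4-oxo-4H-chromen-2-yl]phenoxy}-5,7-dimethoxy-2-(4-methoxyphenyl)-4H-chromen-4-one | COc1ccc(-c2cc(=O)c3c(OC)c(Oc4ccc(-c5cc(=O)c6c(F)cc(OCc7ccccc7)cc6o5)cc4)c(OC)cc3o2)cc1 | intermediate
14 | 6-{4-[5,7-bis(benzyloxy)-4-oxo-4H-chromen-2-yl]phenoxy}-5,7-dimethoxy-2-(4-methoxyphenyl)-4H-chromen-4-one | COc1ccc(-c2cc(=O)c3c(OC)c(Oc4ccc(-c5cc(=O)c6c(OCc7ccccc7)cc(OCc7ccccc7)cc6o5)cc4)c(OC)cc3o2)cc1 | intermediate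
15 | cryptomerin B, 6-[4-(5,7-dihydroxy-4-oxo-4H-chromen-2-yl)phenoxy]-5-hydroxy-7-methoxy-2-(4-methoxyphenyl)-4H-chromen-4-one | COc1ccc(-c2cc(=O)c3c(O)c(Oc4ccc(-c5cc(=O)c6c(O)cc(O)cc6o5)cc4)c(OC)cc3o2)cc1 | target

## Step count and least certain steps

Total step count: 8. Longest linear sequence: 8 steps (1 to 15); compounds 2, 6 and 9 enter as purchased materials.

**Step 6 (key step).** The cis-chelated potassium enolate is a weak nucleophile and the 2,6-difluoroaryl ketone must twist into plane, so closure may be slow. Slow closure would allow intermolecular displacement of the para fluoride by a second enolate, or retro-Claisen cleavage by adventitious hydroxide. Fallback: the pyranone of unit 2 is built from ester 8 by the classical hydroxy-diketone route, without fluorine. The lithium dianion of commercial 1-[2,4-bis(benzyloxy)-6-hydroxyphenyl]ethanone (CC(=O)c1c(O)cc(OCc2ccccc2)cc1OCc1ccccc1), made with LiN(SiMe3)2 in THF at −78 °C → rt, is acylated by 8. This should give 1-[2,4-bis(benzyloxy)-6-hydroxyphenyl]-3-(4-{[5,7-dimethoxy-2-(4-methoxyphenyl)-4-oxo-4H-chromen-6-yl]oxy}phenyl)propane-1,3-dione F1. Cyclodehydration with catalytic TsOH in toluene at 90 °C then closes the ring to 14, where the route is rejoined; compounds 11 to 13 are bypassed. Partial loss of the C5'' benzyl group at this stage would be harmless, since step 8 removes it anyway.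

**Step 4.** The ester may fail to ionise before trace water cleaves the vinyl ether, which would open a Pechmann-type path to the isomeric 4-arylcoumarin; sulfonylation of the anisyl ring is a further risk. Fallback: from 7, both esters are saponified with LiOH in THF/H2O to (Z)-3-[4-(4-carboxyphenoxy)-3,5-dimethoxyphenoxy]-3-(4-methoxyphenyl)prop-2-enoic acid F2. Treatment with (CF3CO)2O in CH2Cl2 forms the mixed anhydrides, and the cinnamoyl one cyclises onto the activated ring without strong acid. A methanol quench converts the remaining aroyl trifluoroacetate into the methyl ester and returns 8.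

**Step 5.** The methyl ester, deactivated by its para aryloxy group, may react slowly. Slow reaction gives the liberated methoxide time to displace fluoride from the ketone or the product, and the enolate time to add to C2 of the flavone. Fallback: from 8, LiOH in THF/H2O at rt gives 4-{[5,7-dimethoxy-2-(4-methoxyphenyl)-4-oxo-4H-chromen-6-yl]oxy}benzoic acid F3. Oxalyl chloride with catalytic DMF in CH2Cl2 gives 4-{[5,7-dimethoxy-2-(4-methoxyphenyl)-4-oxo-4H-chromen-6-yl]oxy}benzoyl chloride F4. Ketone 9 is then C-acylated under soft enolisation (MgBr2·OEt2, i-Pr2NEt, CH2Cl2, rt), which involves no alkoxide and no strong base, to return 11.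

**Step 1.** The phenoxide of 1 is hindered and weakened by its para formyl group, and the ester of 2 is only a moderate activator. The substitution may therefore stall at temperatures where ester hydrolysis by traces of water or degradation of the aldehyde take over. Fallback: from 1, a copper-catalysed Ullmann ether synthesis with methyl 4-iodobenzoate (COC(=O)c1ccc(I)cc1), using CuI, picolinic acid and K3PO4 in DMSO at 90 °C, gives 3 directly. This system tolerates ortho,ortho-disubstituted phenols and creates no new intermediate.

**Step 8.** The non-chelated C7'' benzyl ether may need longer exposure than the C7 methyl ether tolerates, giving over-demethylation. Incomplete trapping of benzyl cations could cause C-benzylation of the phloroglucinol-type ring, and the peri methyl ether may be cleaved incompletely. Fallback: the two deprotections are separated. From 14, hydrogenolysis (H2, Pd/C, THF/EtOAc) gives 6-[4-(5,7-dihydroxy-4-oxo-4H-chromen-2-yl)phenoxy]-5,7-dimethoxy-2-(4-methoxyphenyl)-4H-chromen-4-one F5. AlCl3 in MeCN then removes only the chelated C5 methyl ether and returns 15.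

## Further compounds

F1 | step 6 | 1-[2,4-bis(benzyloxy)-6-hydroxyphenyl]-3-(4-{[5,7-dimethoxy-2-(4-methoxyphenyl)-4-oxo-4H-chromen-6-yl]oxy}phenyl)propane-1,3-dione | COc1ccc(-c2cc(=O)c3c(OC)c(Oc4ccc(C(=O)CC(=O)c5c(O)cc(OCc6ccccc6)cc5OCc7ccccc7)cc4)c(OC)cc3o2)cc1
F2 | step 4 | (Z)-3-[4-(4-carboxyphenoxy)-3,5-dimethoxyphenoxy]-3-(4-methoxyphenyl)prop-2-enoic acid | OC(=O)/C=C(\Oc1cc(OC)c(Oc2ccc(C(=O)O)cc2)c(OC)c1)c1ccc(OC)cc1
F3 | step 5 | 4-{[5,7-dimethoxy-2-(4-methoxyphenyl)-4-oxo-4H-chromen-6-yl]oxy}benzoic acid | OC(=O)c1ccc(Oc2c(OC)cc3oc(-c4ccc(OC)cc4)cc(=O)c3c2OC)cc1
F4 | step 5 | 4-{[5,7-dimethoxy-2-(4-methoxyphenyl)-4-oxo-4H-chromen-6-yl]oxy}benzoyl chloride | ClC(=O)c1ccc(Oc2c(OC)cc3oc(-c4ccc(OC)cc4)cc(=O)c3c2OC)cc1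
F0 | step 1 | none | none
F5 | step 8 | 6-[4-(5,7-dihydroxy-4-oxo-4H-chromen-2-yl)phenoxy]-5,7-dimethoxy-2-(4-methoxyphenyl)-4H-chromen-4-one | COc1ccc(-c2cc(=O)c3c(OC)c(Oc4ccc(-c5cc(=O)c6c(O)cc(O)cc6o5)cc4)c(OC)cc3o2)cc1
A1 | alternative 1 | methyl 4-[4-(benzyloxy)-2,6-dimethoxyphenoxy]benzoate | COC(=O)c1ccc(Oc2c(OC)cc(OCc3ccccc3)cc2OC)cc1
A2 | alternative 1 | methyl coumalate, methyl 2-oxo-2H-pyran-5-carboxylate | COC(=O)c1ccc(=O)oc1
A3 | alternative 1 | 5-(benzyloxy)-2-(ethynyloxy)-1,3-dimethoxybenzene | C#COc1c(OC)cc(OCc2ccccc2)cc1OC
A4 | alternative 2 | 7''-O-pivaloylcryptomerin B | COc1ccc(-c2cc(=O)c3c(O)c(Oc4ccc(-c5cc(=O)c6c(O)cc(OC(=O)C(C)(C)C)cc6o5)cc4)c(OC)cc3o2)cc1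
A5 | alternative 2 | 2-(4-{[7-methoxy-2-(4-methoxyphenyl)-4-oxo-4H-chromen-6-yl]oxy}phenyl)-4-oxo-4H-chromen-7-yl pivalate | COc1ccc(-c2cc(=O)c3cc(Oc4ccc(-c5cc(=O)c6ccc(OC(=O)C(C)(C)C)cc6o5)cc4)c(OC)cc3o2)cc1
A6 | alternative 2 | [RuCl2(p-cymene)]2, dichloro(p-cymene)ruthenium dimer | Cc1ccc(C(C)C)cc1.Cc1ccc(C(C)C)cc1.Cl[Ru]Cl.Cl[Ru]Cl
A7 | alternative 2 | PhI(OCOCF3)2, phenyliodine bis(trifluoroacetate) | FC(F)(F)C(=O)OI(OC(=O)C(F)(F)F)c1ccccc1
A8 | alternative 3 | methyl 4-{[5-hydroxy-7-methoxy-2-(4-methoxyphenyl)-4-oxo-4H-chromen-6-yl]oxy}benzoate | COC(=O)c1ccc(Oc2c(OC)cc3oc(-c4ccc(OC)cc4)cc(=O)c3c2O)cc1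
A9 | alternative 3 | methyl 4-({2-methoxy-3-[6-(4-methoxyphenyl)-4-oxo-4H-pyran-2-yl]-4-oxocyclobut-1-en-1-yl}oxy)benzoate (racemic) | COC(=O)c1ccc(OC2=C(OC)C(c3cc(=O)cc(-c4ccc(OC)cc4)o3)C2=O)cc1
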